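**Plan**

1. Retrosynthetic cuts: (a) the secondary C–OH and the conjugated position of the ring-D double bond go back, by an allylic selenoxide [2,3] shift, to the β,γ-unsaturated ester; (b) in the hydroxy-acid cyclohexene (ring D) the bond from the tertiary carbinol carbon to the carboxyl-bearing carbon and the bond between the two ring-fusion CH carbons shared with the cyclopentane (ring C) are cut together as an intramolecular Diels–Alder reaction; (c) the CH2–CH= bond of the freed dienoate arm (B-alkyl Suzuki); (d) the cyclobutane (ring A) as a keteniminium [2+2] adduct of cyclohexa-1,3-diene.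
2. Forward order: ring A is fused onto the existing six-membered ring (ring B); the dienoate arm is attached to the cyclobutane; ring B is oxidised to the enone; rings C and D close together in the key step; one allylic transposition and deprotection finish.
3. Enabling feature: the tertiary carbinol carbon and its ring-fusion CH neighbour are a ketone carbon and its α-carbon, i.e. an enol ether 2π unit inside ring B. The other four ring-D carbons, C(CO2H)=CH–CH(OH)–CH, are a 2,4-dienoate at a lower oxidation level. The cis-fused cyclobutane holds the one-carbon link to that dienoate on the concave face, directly above the enol ether.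
4. Stereochemistry: the two ring A/B fusion centres come from a C2-symmetric pyrrolidine auxiliary; the octyl carbon from equilibration (exo); the arm-bearing carbon from convex-face hydroboration; the tertiary carbinol and both ring C/D fusion centres from the suprafacial, tether-enforced cycloaddition; the secondary carbinol from the suprafacial [2,3] shift.

Key step: step 8

The enantiomer of the auxiliary that favours the (1S,6S) cycloadduct is the one used.

**Route**

Step 1
Reactants: 1 decanoyl chloride; 2 trans-2,5-dimethylpyrrolidine, as whichever enantiomer delivers (1S,6S,8S)-7 in step 2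
Product: 3 1-(trans-2,5-dimethylpyrrolidin-1-yl)decan-1-one
Conditions: Et3N, CH2Cl2, 0 °C to rt
Reagents that add atoms: none
Why: N-acylation of the secondary amine by the acid chloride (Schotten–Baumann type) should proceed cleanly and touches no stereocentre.

Step 2
Reactants: 3 1-(trans-2,5-dimethylpyrrolidin-1-yl)decan-1-one; 4 cyclohexa-1,3-diene (excess)
Product: 7 (1S,6S,8S)-8-octylbicyclo[4.2.0]oct-2-en-7-one, via keteniminium triflate 5 (not isolated), via cyclobutaniminium triflate 6 (not isolated)
Conditions: Tf2O, 2,4,6-collidine, ClCH2CH2Cl, −20 to 40 °C; then aq. K2CO3, THF, 40 °C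
Reagents that add atoms: water, O
Why: Ghosez keteniminium–alkene [2+2] cycloaddition, in which the iminium carbon should bond to a diene terminus and the octyl-bearing carbon to the internal carbon (ketene-like regiochemistry), the C2-symmetric pyrrolidine should differentiate the enantiotopic faces of the diene and so set the two cis ring-fusion centres, and basic hydrolysis should equilibrate the α-carbon to the exo-octyl (convex-face) epimer.

Step 3
Reactants: 7 (1S,6S,8S)-8-octylbicyclo[4.2.0]oct-2-en-7-one
Product: 8 (1S,6S,8S)-7-methylidene-8-octylbicyclo[4.2.0]oct-2-ene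
Conditions: Ph3PCH3Br, KOtBu, THF, 0 °C to rt
Reagents that add atoms: methyltriphenylphosphonium bromide, C[P+](c1ccccc1)(c1ccccc1)c1ccccc1.[Br-]
Why: Wittig methylenation of the strained, electrophilic cyclobutanone; the neighbouring exo-octyl centre is already the thermodynamic epimer and should not be scrambled.

Step 4
Reactants: 9 ethyl (2E)-4-oxobut-2-enoate
Product: 10 ethyl (2E,4E)-5-iodopenta-2,4-dienoate
Conditions: CrCl2, CHI3, THF, 0 °C
Reagents that add atoms: iodoform, IC(I)I
Why: Takai olefination should convert the aldehyde into the (E)-vinyl iodide with its usual E preference and leave the enoate untouched.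

Step 5
Reactants: 8 (1S,6S,8S)-7-methylidene-8-octylbicyclo[4.2.0]oct-2-ene; 10 ethyl (2E,4E)-5-iodopenta-2,4-dienoate
Product: 12 ethyl (2E,4E)-6-[8-exo-octyl-cis-bicyclo[4.2.0]oct-2-en-7-endo-yl]hexa-2,4-dienoate, via B-alkylborane 11 (not isolated)
Conditions: 9-BBN, THF, 0 °C to rt; then 10, Pd(dppf)Cl2 (5 mol %), AsPh3, Cs2CO3, DMF–THF–H2O, rt
Reagents that add atoms: none
Why: 9-BBN should add boron to the exocyclic CH2 and hydrogen to the ring carbon from the convex face (the concave face is screened by ring B both vicinally and across the four-membered ring, which should outweigh the exo-octyl group next door), so the arm ends up endo and trans to octyl; the cyclic cis-alkene is inert to 9-BBN and the B-alkyl Suzuki–Miyaura coupling keeps the E,E geometry of the iodide.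

Step 6
Reactants: 12 ethyl (2E,4E)-6-[8-exo-octyl-cis-bicyclo[4.2.0]oct-2-en-7-endo-yl]hexa-2,4-dienoate
Product: 13 the 4-hydroxy derivative of 12 (hydroxyl anti to the cyclobutane)
Conditions: SeO2 (0.5 equiv), t-BuOOH, CH2Cl2, rt
Reagents that add atoms: selenium dioxide, O=[Se]=O (transfers the oxygen atom); tert-butyl hydroperoxide, CC(C)(C)OO (restores it)
Why: Sharpless SeO2/t-BuOOH allylic hydroxylation (ene reaction, then [2,3] shift) returns oxygen to the allylic carbon it started from, prefers the ring CH2 over the cyclobutane bridgehead CH and should ignore the electron-poor dienoate; attack on the convex face puts the hydroxyl anti to ring A, a centre that step 7 erases.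

Step 7
Reactants: 13 the 4-hydroxy derivative of 12
Product: 14 ethyl (2E,4E)-6-[7-exo-octyl-3-oxo-cis-bicyclo[4.2.0]oct-4-en-8-endo-yl]hexa-2,4-dienoate
Conditions: Dess–Martin periodinane, CH2Cl2, 0 °C to rt
Reagents that add atoms: none
Why: Dess–Martin oxidation of the allylic alcohol should give the conjugated enone without touching the dienoate; any enone already formed in step 6 converges here.

Step 8
Reactants: 14 ethyl (2E,4E)-6-[7-exo-octyl-3-oxo-cis-bicyclo[4.2.0]oct-4-en-8-endo-yl]hexa-2,4-dienoate
Product: 16 O-TBS tetracyclic β,γ-unsaturated ethyl ester, via silyloxydiene 15 (not isolated)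
Conditions: TBSOTf, Et3N, PhMe, 0 °C to rt; then 80 °C
Reagents that add atoms: tert-butyldimethylsilyl trifluoromethanesulfonate, CC(C)(C)[Si](C)(C)OS(=O)(=O)C(F)(F)F
Why: Soft enolisation of the enone at its α′-CH2 should give the cross-conjugated 2-silyloxy-1,3-cyclohexadiene 15, whose electron-rich enol ether double bond then adds as the 2π partner across the termini of the electron-poor (2E,4E)-dienoate in a concerted, asynchronous, inverse-electron-demand intramolecular Diels–Alder reaction (the bond from the enol ether β-carbon to the dienoate δ-carbon leading). The closest known reactions are the thermal cyclisations of 7,8-disubstituted bicyclo[4.2.0]octa-2,4-dienes onto CH2-linked dienes in the endiandric acid series and Diels–Alder additions of silyl enol ethers to electron-poor dienes. The cyclopentane closes through the three-atom tether (formally 5-exo at the diene terminus) and the cyclohexene closes as the [4+2] ring itself. The silyloxy carbon and the neighbouring ring-fusion CH come out cis because the enol ether is a ring (Z) alkene and the addition is suprafacial on the concave face, the only face the endo CH2 arm can reach; the second ring-fusion CH comes out trans to the first because the arm enters from above ring B and forces the diene to lie outside that ring (exo transition state), and the ester-bearing carbon follows from the E geometry of the enoate. The step needs periselectivity (enol ether as 2π partner, not the silyloxydiene as 4π partner), which the one-carbon link between cyclobutane and diene should secure as in the endiandric precedent, and it needs to outrun electrocyclic opening of the bicyclo[4.2.0]octadiene, which the matched donor/acceptor pairing and the 80 °C ceiling are meant to secure.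

Step 9
Reactants: 16 O-TBS tetracyclic β,γ-unsaturated ethyl ester
Product: 18 α-phenylselanyl ester of 16, via lithium dienolate 17 (not isolated)
Conditions: LiN(iPr)2, THF, −78 °C; then PhSeCl, −78 °C
Reagents that add atoms: benzeneselenenyl chloride, Cl[Se]c1ccccc1
Why: Kinetic deprotonation at the doubly activated carbon α to the ester gives the dienolate, which should be selenenylated at the α-carbon (Reich α-selenenylation) pseudoaxially on the face opposite the axial ring-B carbon of the neighbouring silyloxy carbon, i.e. cis to the silyloxy group.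

Step 10
Reactants: 18 α-phenylselanyl ester of 16
Product: 21 O-TBS ethyl ester of the target, via allylic selenoxide 19 (not isolated), via allylic selenenate 20 (not isolated)
Conditions: H2O2 (30% aq.), pyridine, CH2Cl2, 0 °C to rt
Reagents that add atoms: hydrogen peroxide, OO
Why: Oxidation to the allylic selenoxide should trigger the [2,3]-sigmatropic selenoxide–selenenate rearrangement, which moves the double bond into conjugation with the ester and delivers oxygen suprafacially to the γ-carbon on the face that carried selenium, so the secondary hydroxyl ends up cis to the silyloxy group; syn elimination cannot compete because the only β-hydrogen is vinylic.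

Step 11
Reactants: 21 O-TBS ethyl ester of the target
Product: 23 CNP0106718.3, via dihydroxy ethyl ester 22 (not isolated)
Conditions: Bu4NF, THF, 0 to 40 °C; then LiOH, THF–MeOH–H2O, rt; then 0.5 M HCl to pH 4, 0 °C
Reagents that add atoms: lithium hydroxide, [Li+].[OH-]
Why: Fluoride cleaves the tertiary silyl ether and hydroxide saponifies the ethyl ester (acyl–oxygen cleavage) without touching a stereocentre, and mild acidification should spare the doubly allylic tertiary alcohol.

**Compound list**

1 | decanoyl chloride | CCCCCCCCCC(=O)Cl | starting material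
2 | trans-2,5-dimethylpyrrolidine (one enantiomer; auxiliary stereochemistry not shown here or in 3, 5 and 6) | CC1CCC(C)N1 | starting material
3 | 1-(trans-2,5-dimethylpyrrolidin-1-yl)decan-1-one | CCCCCCCCCC(=O)N1C(C)CCC1C | intermediate
4 | cyclohexa-1,3-diene | C1=CC=CCC1 | starting material
5 | trans-1-(dec-1-en-1-ylidene)-2,5-dimethylpyrrolidin-1-ium trifluoromethanesulfonate (keteniminium salt) | CCCCCCCCC=C=[N+]1C(C)CCC1C.[O-]S(=O)(=O)C(F)(F)F | intermediate
6 | trans-2,5-dimethyl-1-[8-octylbicyclo[4.2.0]oct-2-en-7-ylidene]pyrrolidin-1-ium trifluoromethanesulfonate, ring-fusion carbons as in 7, both epimers at the octyl carbon | CCCCCCCCC1[C@@H]2C=CCC[C@@H]2C1=[N+]3C(C)CCC3C.[O-]S(=O)(=O)C(F)(F)F | intermediate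
7 | (1S,6S,8S)-8-octylbicyclo[4.2.0]oct-2-en-7-one (cis-fused, octyl exo) | CCCCCCCC[C@H]1[C@@H]2C=CCC[C@@H]2C1=O | intermediate
8 | (1S,6S,8S)-7-methylidene-8-octylbicyclo[4.2.0]oct-2-ene | CCCCCCCC[C@H]1[C@@H]2C=CCC[C@@H]2C1=C | intermediate
9 | ethyl (2E)-4-oxobut-2-enoate | CCOC(=O)/C=C/C=O | starting material
10 | ethyl (2E,4E)-5-iodopenta-2,4-dienoate | CCOC(=O)/C=C/C=C/I | intermediate
11 | 9-{[8-exo-octyl-cis-bicyclo[4.2.0]oct-2-en-7-endo-yl]methyl}-9-borabicyclo[3.3.1]nonane (ring carbons as in 8) | CCCCCCCC[C@H]1[C@@H]2C=CCC[C@@H]2[C@@H]1CB3C4CCCC3CCC4 | intermediate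
12 | ethyl (2E,4E)-6-[8-exo-octyl-cis-bicyclo[4.2.0]oct-2-en-7-endo-yl]hexa-2,4-dienoate (arm trans to octyl, on the face of ring B) | CCCCCCCC[C@H]1[C@@H]2C=CCC[C@@H]2[C@@H]1C/C=C/C=C/C(=O)OCC | intermediate
13 | 4-hydroxy derivative of 12 (allylic hydroxyl on ring B, anti to the cyclobutane) | CCCCCCCC[C@H]1[C@@H]2C=C[C@@H](O)C[C@@H]2[C@@H]1C/C=C/C=C/C(=O)OCC | intermediate
14 | ethyl (2E,4E)-6-[7-exo-octyl-3-oxo-cis-bicyclo[4.2.0]oct-4-en-8-endo-yl]hexa-2,4-dienoate (bicycle renumbered so that the ketone is C-3) | CCCCCCCC[C@H]1[C@@H]2C=CC(=O)C[C@@H]2[C@@H]1C/C=C/C=C/C(=O)OCC | intermediate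
15 | ethyl (2E,4E)-6-[3-(tert-butyldimethylsilyloxy)-7-exo-octyl-cis-bicyclo[4.2.0]octa-2,4-dien-8-endo-yl]hexa-2,4-dienoate | CCCCCCCC[C@H]1[C@@H]2C=CC(O[Si](C)(C)C(C)(C)C)=C[C@@H]2[C@@H]1C/C=C/C=C/C(=O)OCC | intermediate
16 | tetracyclic adduct: target skeleton with tertiary O-TBS, ethyl ester on an sp3 carbon, ring-D alkene β,γ to the ester, no secondary hydroxyl; rings B/D cis-fused, rings C/D trans-fused; silyloxy group, adjacent ring-fusion H and ester on one face | CCCCCCCC[C@H]1[C@@H]2C=C[C@]3(O[Si](C)(C)C(C)(C)C)[C@@H](C(=O)OCC)C=C[C@H]4C[C@H]1[C@H]2[C@@H]43 | intermediate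
17 | lithium dienolate of 16 | CCCCCCCC[C@H]1[C@@H]2C=C[C@]3(O[Si](C)(C)C(C)(C)C)C(=C([O-])OCC)C=C[C@H]4C[C@H]1[C@H]2[C@@H]43.[Li+] | intermediate
18 | α-phenylselanyl ester (selenium cis to the silyloxy group) | CCCCCCCC[C@H]1[C@@H]2C=C[C@]3(O[Si](C)(C)C(C)(C)C)[C@@](C(=O)OCC)([Se]c5ccccc5)C=C[C@H]4C[C@H]1[C@H]2[C@@H]43 | intermediate
19 | allylic selenoxide of 18 (configuration at selenium not defined) | CCCCCCCC[C@H]1[C@@H]2C=C[C@]3(O[Si](C)(C)C(C)(C)C)[C@@](C(=O)OCC)([Se](=O)c5ccccc5)C=C[C@H]4C[C@H]1[C@H]2[C@@H]43 | intermediate
20 | allylic selenenate (O–SePh on the secondary carbinol carbon, conjugated ester) | CCCCCCCC[C@H]1[C@@H]2C=C[C@]3(O[Si](C)(C)C(C)(C)C)C(C(=O)OCC)=C[C@@H](O[Se]c5ccccc5)[C@H]4C[C@H]1[C@H]2[C@@H]43 | intermediate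
21 | ethyl ester of the target with the tertiary hydroxyl as TBS ether | CCCCCCCC[C@H]1[C@@H]2C=C[C@]3(O[Si](C)(C)C(C)(C)C)C(C(=O)OCC)=C[C@@H](O)[C@H]4C[C@H]1[C@H]2[C@@H]43 | intermediate
22 | ethyl ester of the target | CCCCCCCC[C@H]1[C@@H]2C=C[C@]3(O)C(C(=O)OCC)=C[C@@H](O)[C@H]4C[C@H]1[C@H]2[C@@H]43 | intermediate
23 | CNP0106718.3: cyclobutane–cyclohexene–cyclopentane–cyclohexene tetracycle with exo-octyl on the cyclobutane, tertiary and secondary hydroxyls cis on ring D, conjugated carboxylic acid | CCCCCCCC[C@H]1[C@@H]2C=C[C@]3(O)C(C(=O)O)=C[C@@H](O)[C@H]4C[C@H]1[C@H]2[C@@H]43 | target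

**Step count and risks**

Total step count: 11. Longest linear sequence: 10 steps (steps 1–3 and 5–11; step 4 makes the coupling partner).

Steps most likely to fail:

Step 8. The bicyclo[4.2.0]octa-2,4-diene unit of the silyloxydiene may open and reclose electrocyclically at 80 °C, which would erode enantiomeric purity before the cycloaddition is complete, or the silyloxydiene may react as the 4π partner. The fallback sets out from 14 and returns at 16, and makes the same two bonds by an anionic Michael–aldol sequence at low temperature. LiN(SiMe3)2 in THF at −78 °C gives the cross-conjugated lithium dienolate of 14. On warming to −20 °C it should add through its α′-carbon to the δ-carbon of the dienoate (1,6-addition, 5-exo), and the ester dienolate so formed should close onto the ketone by aldol addition. A cold NH4Cl quench gives the tertiary hydroxy ester F1, and TBSOTf with 2,6-lutidine (CH2Cl2, 0 °C) converts it into 16.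

Step 9. The selenium electrophile may enter on the upper face of the dienolate (poor facial selectivity), and the suprafacial shift of step 10 would then carry the error to the secondary carbinol carbon. The fallback sets out from 16 and returns at 21. The epimeric selenide F2 is oxidised as in step 10 to the epimeric allylic alcohol F3. Mitsunobu inversion (4-nitrobenzoic acid, PPh3, diisopropyl azodicarboxylate, THF, 0 °C) gives the inverted 4-nitrobenzoate F4, and K2CO3 in ethanol removes the benzoate to give 21.

Step 2. The auxiliary may discriminate the two faces of the diene poorly (low enantiomeric excess), or the keteniminium salt may be lost to oligomerisation. The fallback sets out from 1 and 4 and returns at 7. Octylketene, generated from 1 with Et3N, is added to 4 under EtAlCl2 promotion (CH2Cl2, −78 °C) and the adduct is equilibrated with DBU to the racemic exo-octyl ketone F5. LiBH(sBu)3 (THF, −78 °C) reduces it from the convex face to the racemic endo alcohol F6. Lipase-catalysed acetylation (lipase from Burkholderia cepacia, vinyl acetate, tert-butyl methyl ether) is a kinetic resolution that should leave the alcohol of the required series F7 and convert its antipode into the acetate F8. If the enzyme prefers the other enantiomer, the acetate fraction is taken and methanolysed instead. Dess–Martin oxidation of the resolved alcohol F7 returns 7.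

**Further compounds**

F1 | step 8 | tertiary hydroxy ester (16 without the silyl group) | CCCCCCCC[C@H]1[C@@H]2C=C[C@]3(O)[C@@H](C(=O)OCC)C=C[C@H]4C[C@H]1[C@H]2[C@@H]43
F2 | step 9 | epimer of 18 at the selenium-bearing carbon (selenium trans to the silyloxy group) | CCCCCCCC[C@H]1[C@@H]2C=C[C@]3(O[Si](C)(C)C(C)(C)C)[C@](C(=O)OCC)([Se]c5ccccc5)C=C[C@H]4C[C@H]1[C@H]2[C@@H]43
F3 | step 9 | epimer of 21 at the secondary carbinol carbon | CCCCCCCC[C@H]1[C@@H]2C=C[C@]3(O[Si](C)(C)C(C)(C)C)C(C(=O)OCC)=C[C@H](O)[C@H]4C[C@H]1[C@H]2[C@@H]43
F4 | step 9 | 4-nitrobenzoate of 21 | CCCCCCCC[C@H]1[C@@H]2C=C[C@]3(O[Si](C)(C)C(C)(C)C)C(C(=O)OCC)=C[C@@H](OC(=O)c5ccc(cc5)[N+](=O)[O-])[C@H]4C[C@H]1[C@H]2[C@@H]43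
F5 | step 2 | racemic 8-exo-octyl-cis-bicyclo[4.2.0]oct-2-en-7-one (both enantiomers) | CCCCCCCC[C@H]1[C@@H]2C=CCC[C@@H]2C1=O.CCCCCCCC[C@@H]1[C@H]2C=CCC[C@H]2C1=O
F6 | step 2 | racemic 8-exo-octyl-cis-bicyclo[4.2.0]oct-2-en-7-endo-ol (both enantiomers) | CCCCCCCC[C@H]1[C@@H]2C=CCC[C@@H]2[C@@H]1O.CCCCCCCC[C@@H]1[C@H]2C=CCC[C@H]2[C@H]1O
F7 | step 2 | resolved endo alcohol of the series of 7 | CCCCCCCC[C@H]1[C@@H]2C=CCC[C@@H]2[C@@H]1O
F8 | step 2 | acetate of the antipodal endo alcohol | CCCCCCCC[C@@H]1[C@H]2C=CCC[C@H]2[C@H]1OC(C)=O
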